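**Assumptions:** Decalin numbering is used throughout: C1 carries the propenyl group, C2 the acyl group, C4 and C7 the methyl groups. The SMILES decodes as (4aS,7S,8aS), a trans-fused ring system with the 7-methyl group equatorial, and this maps onto (S)-citronellal. Compounds 1, 2, 8, 10, 13 and 14 are taken as catalogue chemicals.

## Retrosynthetic overview

1. The target comes from global O-deprotection of its 2,4-dimethoxypyridine / O-benzyl masked form. The C1=C2 alkene comes from dehydrogenation of the corresponding octalin ketone.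
2. Both carbocycles form at once in an intramolecular inverse-demand Diels–Alder reaction of an acyclic all-E tetraenone. It makes the C1–C2 and C4a–C8a bonds, and the C7 methyl group steers the tether.
3. The tetraenone comes from a 3-lithio-2,4-dimethoxy-5-arylpyridine and a tetraenyl Weinreb amide. The pyridine ring is bought and its aryl group is attached by Suzuki coupling.
4. The Weinreb amide comes from (S)-citronellal by two-directional olefination: a crotyl HWE at the CHO end, then cleavage of the prenyl end followed by a Wittig and an HWE reaction.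
5. Ring order: pyridine (purchased), then cyclohexane and cyclohexene together in the cycloaddition, then the cyclohexadiene by oxidation.

## Route

**Step 1**
Reactants: 1 (S)-citronellal; 2 diethyl (E)-but-2-enylphosphonate
Product: 4 (2E,4E,7S)-7,11-dimethyldodeca-2,4,10-triene, via lithiated phosphonate 3 (not isolated)
Conditions: 2, n-BuLi, THF, −78 °C; HMPA; then 1, −78 °C → rt
Reagents that add atoms: 2 diethyl (E)-but-2-enylphosphonate, C/C=C/CP(=O)(OCC)OCC
Why: Horner–Wadsworth–Emmons olefination with an α-lithiated allylic phosphonate in THF/HMPA gives the (E,E)-diene, and the C7 stereocentre bought with citronellal is β to the aldehyde and is not touched.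

**Step 2**
Reactants: 4 (2E,4E,7S)-7,11-dimethyldodeca-2,4,10-triene
Product: 7 (4S,6E,8E)-4-methyldeca-6,8-dienal, via epoxide 5 (not isolated), via diol 6 (not isolated)
Conditions: mCPBA (1.0 equiv), CH2Cl2, −10 °C; solvent swap; H5IO6, THF/H2O, 0 °C
Reagents that add atoms: mCPBA, O=C(OO)c1cccc(Cl)c1
Why: Prilezhaev epoxidation picks the isolated trisubstituted alkene over the conjugated disubstituted diene (the selectivity seen with myrcene), and periodic acid then hydrolyses the epoxide and cleaves the glycol (Malaprade cleavage) to the aldehyde.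

**Step 3**
Reactants: 7 (4S,6E,8E)-4-methyldeca-6,8-dienal; 8 2-(triphenylphosphoranylidene)propanal
Product: 9 (2E,6S,8E,10E)-2,6-dimethyldodeca-2,8,10-trienal
Conditions: CH2Cl2, 40 °C, 24 h
Reagents that add atoms: 8 2-(triphenylphosphoranylidene)propanal, CC(C=O)=P(c1ccccc1)(c1ccccc1)c1ccccc1
Why: Wittig reaction of a stabilised ylide gives the (E)-trisubstituted enal, and the low temperature keeps the enal and diene from a premature normal-demand cycloaddition.

**Step 4**
Reactants: 9 (2E,6S,8E,10E)-2,6-dimethyldodeca-2,8,10-trienal; 10 diethyl {2-[methoxy(methyl)amino]-2-oxoethyl}phosphonate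
Product: 12 (2E,4E,8S,10E,12E)-N-methoxy-N,4,8-trimethyltetradeca-2,4,10,12-tetraenamide, via sodium phosphonate carbanion 11 (not isolated)
Conditions: 10, NaH, THF, 0 °C; then 9, 0 °C → rt
Reagents that add atoms: 10 diethyl {2-[methoxy(methyl)amino]-2-oxoethyl}phosphonate, CCOP(=O)(CC(=O)N(C)OC)OCC
Why: Horner–Wadsworth–Emmons reaction of a stabilised phosphonate with a non-enolisable enal is highly E-selective and delivers the dienyl Weinreb amide directly at the acyl oxidation level.

**Step 5**
Reactants: 13 5-bromo-2,4-dimethoxypyridine; 14 4-(benzyloxy)phenylboronic acid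
Product: 15 5-[4-(benzyloxy)phenyl]-2,4-dimethoxypyridine
Conditions: Pd(dppf)Cl2 (3 mol %), K2CO3, dioxane/H2O, 85 °C
Reagents that add atoms: 14 4-(benzyloxy)phenylboronic acid, OB(O)c1ccc(OCc2ccccc2)cc1
Why: Suzuki–Miyaura coupling of a heteroaryl bromide with an arylboronic acid is routine, and the methyl and benzyl ethers are inert to it.

**Step 6**
Reactants: 15 5-[4-(benzyloxy)phenyl]-2,4-dimethoxypyridine; 12 (2E,4E,8S,10E,12E)-N-methoxy-N,4,8-trimethyltetradeca-2,4,10,12-tetraenamide
Product: 18 (2E,4E,8S,10E,12E)-1-{5-[4-(benzyloxy)phenyl]-2,4-dimethoxypyridin-3-yl}-4,8-dimethyltetradeca-2,4,10,12-tetraen-1-one, via 3-lithiopyridine 16 (not isolated), via tetrahedral lithium adduct 17 (not isolated)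
Conditions: 15, n-BuLi (1.05 equiv), THF, −78 → −20 °C; then 12, −78 → 0 °C; H2O quench
Reagents that add atoms: 15 5-[4-(benzyloxy)phenyl]-2,4-dimethoxypyridine, COc1cc(OC)c(-c2ccc(OCc3ccccc3)cc2)cn1
Why: Directed ortho-metalation takes the C3–H flanked by two methoxy groups, and Weinreb ketone synthesis stops at the chelated adduct, so the dienone appears only on quench without over-addition.

**Step 7**
Reactants: 18 the tetraenone
Product: 19 {5-[4-(benzyloxy)phenyl]-2,4-dimethoxypyridin-3-yl}{(1R,2R,4aS,7S,8aR)-4,7-dimethyl-1-[(E)-prop-1-enyl]-1,2,4a,5,6,7,8,8a-octahydronaphthalen-2-yl}methanone (trans-fused; H-1, H-2 and H-4a on one face, H-8a on the other; 7-Me equatorial)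
Conditions: PhMe (0.01 M), BHT (cat.), 110 °C, sealed tube, 36 h
Reagents that add atoms: none
Why: In this intramolecular inverse-electron-demand Diels–Alder reaction the electron-poor dienone (C2=C3–C4=C4a) adds the proximal alkene of the electron-rich diene (C8a=C1) through a chair-like tether with the C7 methyl group equatorial, which sets C4a and C8a trans and all-equatorial, while the E,E,E geometry sets the C1 and C2 centres that are erased in step 8.

**Step 8**
Reactants: 19 the octalin ketone
Product: 22 {5-[4-(benzyloxy)phenyl]-2,4-dimethoxypyridin-3-yl}{(4aS,7S,8aS)-4,7-dimethyl-1-[(E)-prop-1-enyl]-4a,5,6,7,8,8a-hexahydronaphthalen-2-yl}methanone, via lithium dienolate 20 (not isolated), via alpha-sulfilimine adduct 21 (not isolated)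
Conditions: LDA (1.05 equiv), THF, −78 → −40 °C; then N-tert-butylbenzenesulfinimidoyl chloride (1.05 equiv), −78 °C
Reagents that add atoms: none
Why: In the Mukaiyama dehydrogenation the doubly activated C2–H is removed, sulfur enters at C2 opposite the propenyl group and therefore syn to H-1, and the only β-hydrogen available for the five-centre syn-elimination is H-1, so C1=C2 forms regiospecifically while C4a, C7 and C8a stay untouched.

**Step 9**
Reactants: 22 the protected dienone
Product: 24 ilicicolin J, via tris(trimethylsilyl) ether 23 (not isolated)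
Conditions: TMSCl, NaI, MeCN, 0 °C → rt, dark; then MeOH, aq. Na2S2O3
Reagents that add atoms: none
Why: In this silyl iodide ether cleavage the TMSI made in situ silylates the pyridine nitrogen and the ether oxygens, iodide removes the two activated pyridyl methyl groups and the benzyl group by SN2, and methanolysis of the silyl ethers releases the 4-hydroxy-2-pyridone and the phenol with no effect on any stereocentre.

## Compound list

1 | (S)-citronellal | O=CC[C@@H](C)CCC=C(C)C | starting material
2 | diethyl (E)-but-2-enylphosphonate | C/C=C/CP(=O)(OCC)OCC | starting material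
3 | α-lithiated diethyl (E)-but-2-enylphosphonate | C/C=C/C([Li])P(=O)(OCC)OCC | intermediate
4 | (2E,4E,7S)-7,11-dimethyldodeca-2,4,10-triene | C/C=C/C=C/C[C@@H](C)CCC=C(C)C | intermediate
5 | 10,11-epoxide of 4 (epimers at the epoxide CH) | C/C=C/C=C/C[C@@H](C)CCC1OC1(C)C | intermediate
6 | 10,11-diol of 4 (epimers at the carbinol CH) | C/C=C/C=C/C[C@@H](C)CCC(O)C(C)(C)O | intermediate
7 | (4S,6E,8E)-4-methyldeca-6,8-dienal | C/C=C/C=C/C[C@@H](C)CCC=O | intermediate
8 | 2-(triphenylphosphoranylidene)propanal | CC(C=O)=P(c1ccccc1)(c1ccccc1)c1ccccc1 | starting material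
9 | (2E,6S,8E,10E)-2,6-dimethyldodeca-2,8,10-trienal | C/C=C/C=C/C[C@@H](C)CC/C=C(\C)C=O | intermediate
10 | diethyl {2-[methoxy(methyl)amino]-2-oxoethyl}phosphonate | CCOP(=O)(CC(=O)N(C)OC)OCC | starting material
11 | sodium carbanion of 10 | [Na+].CCOP(=O)(OCC)[CH-]C(=O)N(C)OC | intermediate
12 | (2E,4E,8S,10E,12E)-N-methoxy-N,4,8-trimethyltetradeca-2,4,10,12-tetraenamide | C/C=C/C=C/C[C@@H](C)CC/C=C(C)/C=C/C(=O)N(C)OC | intermediate
13 | 5-bromo-2,4-dimethoxypyridine | COc1cc(OC)c(Br)cn1 | starting material
14 | 4-(benzyloxy)phenylboronic acid | OB(O)c1ccc(OCc2ccccc2)cc1 | starting material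
15 | 5-[4-(benzyloxy)phenyl]-2,4-dimethoxypyridine | COc1cc(OC)c(-c2ccc(OCc3ccccc3)cc2)cn1 | intermediate
16 | 3-lithio derivative of 15 | COc1ncc(-c2ccc(OCc3ccccc3)cc2)c(OC)c1[Li] | intermediate
17 | tetrahedral lithium adduct of 16 and 12 | C/C=C/C=C/C[C@@H](C)CC/C=C(C)/C=C/C(O[Li])(N(C)OC)c1c(OC)ncc(-c2ccc(OCc3ccccc3)cc2)c1OC | intermediate
18 | (2E,4E,8S,10E,12E)-tetraenone | C/C=C/C=C/C[C@@H](C)CC/C=C(C)/C=C/C(=O)c1c(OC)ncc(-c2ccc(OCc3ccccc3)cc2)c1OC | intermediate
19 | (1R,2R,4aS,7S,8aR)-octalin ketone (Diels–Alder adduct) | C/C=C/[C@H]1[C@@H](C(=O)c2c(OC)ncc(-c3ccc(OCc4ccccc4)cc3)c2OC)C=C(C)[C@H]2CC[C@H](C)C[C@H]12 | intermediate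
20 | lithium dienolate of 19 | C/C=C/[C@H]1C(=C(O[Li])c2c(OC)ncc(-c3ccc(OCc4ccccc4)cc3)c2OC)C=C(C)[C@H]2CC[C@H](C)C[C@H]12 | intermediate
21 | C2 S-phenyl-N-tert-butylsulfilimine adduct (S on the face of H-1) | C/C=C/[C@H]1[C@@](S(=NC(C)(C)C)c2ccccc2)(C(=O)c2c(OC)ncc(-c3ccc(OCc4ccccc4)cc3)c2OC)C=C(C)[C@H]2CC[C@H](C)C[C@H]12 | intermediate
22 | (4aS,7S,8aS)-protected ilicicolin J (2,4-di-O-methyl, O-benzyl) | C/C=C/C1=C(C(=O)c2c(OC)ncc(-c3ccc(OCc4ccccc4)cc3)c2OC)C=C(C)[C@H]2CC[C@H](C)C[C@H]12 | intermediate
23 | tris(trimethylsilyl) ether of ilicicolin J | C/C=C/C1=C(C(=O)c2c(O[Si](C)(C)C)ncc(-c3ccc(O[Si](C)(C)C)cc3)c2O[Si](C)(C)C)C=C(C)[C@H]2CC[C@H](C)C[C@H]12 | intermediate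
24 | ilicicolin J, 4-hydroxy-5-(4-hydroxyphenyl)-3-{[(4aS,7S,8aS)-4,7-dimethyl-1-[(E)-prop-1-enyl]-4a,5,6,7,8,8a-hexahydronaphthalen-2-yl]carbonyl}pyridin-2(1H)-one | C/C=C/C1=C(C(=O)c2c(O)c(-c3ccc(O)cc3)c[nH]c2=O)C=C(C)[C@H]2CC[C@H](C)C[C@H]12 | target

## Step count

- Total steps: 9.
- Longest linear sequence: 8 (steps 1, 2, 3, 4, 6, 7, 8, 9).

## Steps most likely to fail

**Step 8 (dehydrogenation).**
- Risk: sulfur may enter at C2 on the face anti to H-1, which leaves no syn β-hydrogen, or the allylic sulfilimine may undergo a [2,3]-shift.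
- Fallback from 19, returning at 22: this is a halogenation and anti-elimination sequence that has the opposite stereochemical requirement.
- Soft enolisation of 19 with TMSOTf/Et3N gives the trimethylsilyl dienol ether F4.
- NBS at −78 °C converts it into the axial C2 bromide F5, whose C–Br bond is antiperiplanar to the axial H-1.
- DBU in toluene then removes HBr by E2 elimination to give 22.
- A γ-bromide at C4, if formed instead, reaches the same diene by 1,4-elimination.

**Step 7 (cycloaddition).**
- Risk: the (E,E)-diene terminus can act as the 4π partner toward C4=C4a in a normal-demand mode, which builds a quaternary C4. The trans/cis ratio of the ring fusion may also be modest.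
- Fallback from 12, returning at 19: the cycloaddition is moved ahead of the fragment coupling, onto a smaller substrate with no basic pyridine nitrogen that can be activated by a Lewis acid.
- DIBAL-H reduces 12 to the tetraenal F1.
- F1 is cyclised (Me2AlCl, CH2Cl2, −78 → −20 °C, or heat), and the octalin carbaldehyde F2 is separated from its isomers at this cheap stage.
- The aryllithium 16 adds to F2 to give the carbinol F3.
- Dess–Martin oxidation of F3 gives 19.

**Step 9 (global deprotection).**
- Risk: the cross-conjugated trienone may not tolerate TMSI and traces of HI, and benzyl iodide may re-alkylate the product.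
- Fallback from 19, returning at 23: the order of events is inverted, so the ether cleavage is done on the robust mono-alkene stage and the oxidation comes last under neutral conditions.
- Compound 19 is treated with TMSCl/NaI to give the tris(trimethylsilyl) ether of the octalin ketone F6.
- After the volatiles are removed, F6 is enol-silylated with TMSOTf/Et3N to the tetrakis(trimethylsilyl) dienol ether F7.
- Saegusa–Ito oxidation of F7 with Pd(OAc)2 in MeCN gives 23, which methanolysis converts into 24 as in the main route.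

## Further compounds

F1 | step 7 | (2E,4E,8S,10E,12E)-4,8-dimethyltetradeca-2,4,10,12-tetraenal | C/C=C/C=C/C[C@@H](C)CC/C=C(C)/C=C/C=O
F2 | step 7 | trans-fused 4,7-dimethyl-1-[(E)-prop-1-enyl]-1,2,4a,5,6,7,8,8a-octahydronaphthalene-2-carbaldehyde (configuration as in 19) | C/C=C/[C@H]1[C@@H](C=O)C=C(C)[C@H]2CC[C@H](C)C[C@H]12
F3 | step 7 | carbinol from F2 and 16 (epimers at the carbinol carbon) | C/C=C/[C@H]1[C@@H](C(O)c2c(OC)ncc(-c3ccc(OCc4ccccc4)cc3)c2OC)C=C(C)[C@H]2CC[C@H](C)C[C@H]12
F4 | step 8 | trimethylsilyl dienol ether of 19 | C/C=C/[C@H]1C(=C(O[Si](C)(C)C)c2c(OC)ncc(-c3ccc(OCc4ccccc4)cc3)c2OC)C=C(C)[C@H]2CC[C@H](C)C[C@H]12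
F5 | step 8 | C2 bromide of 19 (Br anti to H-1) | C/C=C/[C@H]1[C@](Br)(C(=O)c2c(OC)ncc(-c3ccc(OCc4ccccc4)cc3)c2OC)C=C(C)[C@H]2CC[C@H](C)C[C@H]12
F6 | step 9 | tris(trimethylsilyl) ether of the deprotected octalin ketone | C/C=C/[C@H]1[C@@H](C(=O)c2c(O[Si](C)(C)C)ncc(-c3ccc(O[Si](C)(C)C)cc3)c2O[Si](C)(C)C)C=C(C)[C@H]2CC[C@H](C)C[C@H]12
F7 | step 9 | tetrakis(trimethylsilyl) dienol ether | C/C=C/[C@H]1C(=C(O[Si](C)(C)C)c2c(O[Si](C)(C)C)ncc(-c3ccc(O[Si](C)(C)C)cc3)c2O[Si](C)(C)C)C=C(C)[C@H]2CC[C@H](C)C[C@H]12
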